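**Plan**

- Labels: ring A is the quinone with the 2-(2-methoxyphenyl)ethyl chain. Ring B is the quinone with the 2-phenylethyl chain, numbered C1 (bonded to ring A), C2 (CH2CH2Ph), C3 (C=O), C4 (OH), C5 (CH3), C6 (C=O).
- Retrosynthesis: both hydroxyquinones go back to alkoxyquinones and then to hydroquinone ethers. Ring B is cut at C3–C4 and re-closed C3–C6 to a cyclobutenone. The four-membered ring is cut at C1–ring A (aryllithium), C6–C5 (vinyllithium) and C2–CH2 (Grignard reagent), back to diisopropyl squarate. Ring A goes back to 1,2,4-trimethoxybenzene (side-chain C=C, CHO, Br, CH3).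
- Forward: ring A is completed first as an aryl bromide. The squarate is substituted three times. Ring B then forms in one thermal operation, one oxidation makes both quinones, and one hydrolysis frees both OH groups.
- Enabling feature: in ring B the para oxygenated carbons C3 and C6 with C2=C1 between them are a cyclobutenone in disguise, and C5(CH3)=C4(O) is an enol ether. O=C3=C2–C1=C6(O)–C5=C4(O) is a dienylketene, so opening of the C3–C6 bond and 6π closure C3–C4 gives the fully substituted ring with every substituent in place.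
- Stereochemistry: the target has no stereocentre. The racemic quaternary carbon of the cyclobutenones and the enol ether geometry are erased on aromatization.

Key step: step 10

Remark: the target carries no stereodescriptors, so the tetra-ortho-substituted biquinone axis is treated as configurationally undefined.

**Step 1**
Reactants: 1 1,2,4-trimethoxybenzene
Product: 3 1,2,4-trimethoxy-3-methylbenzene, via aryllithium 2 (not isolated)
Conditions: n-BuLi, THF, 0 °C to rt; then MeI, 0 °C to rt
Reagents that add atoms: iodomethane, CI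
Why: Directed ortho-metalation should occur at the position flanked by two methoxy groups, and SN2 methylation follows.

**Step 2**
Reactants: 3 1,2,4-trimethoxy-3-methylbenzene
Product: 4 1-bromo-2,4,5-trimethoxy-3-methylbenzene
Conditions: NBS, MeCN, 0 °C to rt
Reagents that add atoms: N-bromosuccinimide, O=C1CCC(=O)N1Br
Why: Electrophilic aromatic bromination should go to position 5 (para to the 2-methoxy and ortho to the 4-methoxy group), which is more activated than position 6.

**Step 3**
Reactants: 4 1-bromo-2,4,5-trimethoxy-3-methylbenzene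
Product: 6 2-bromo-3,5,6-trimethoxy-4-methylbenzaldehyde, via alpha-chloro ether 5 (not isolated)
Conditions: Cl2CHOMe, TiCl4, CH2Cl2, −20 to 0 °C; then H2O
Reagents that add atoms: dichloromethyl methyl ether, COC(Cl)Cl; water, O
Why: Rieche formylation should take the only free ring position (ortho to methoxy, para to methyl), and aqueous work-up hydrolyses the alpha-chloro ether to the aldehyde.

**Step 4**
Reactants: 6 2-bromo-3,5,6-trimethoxy-4-methylbenzaldehyde; 7 (2-methoxybenzyl)triphenylphosphonium chloride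
Product: 9 1-bromo-2,4,5-trimethoxy-3-methyl-6-[2-(2-methoxyphenyl)ethenyl]benzene (E/Z mixture), via ylide 8 (not isolated)
Conditions: 7, KOt-Bu, THF, 0 °C; then 6, 0 °C to rt
Reagents that add atoms: none
Why: Wittig olefination with a semi-stabilized ylide; the alkene geometry is irrelevant because the double bond is reduced next.

**Step 5**
Reactants: 9 1-bromo-2,4,5-trimethoxy-3-methyl-6-[2-(2-methoxyphenyl)ethenyl]benzene
Product: 10 1-bromo-2,4,5-trimethoxy-3-methyl-6-[2-(2-methoxyphenyl)ethyl]benzene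
Conditions: TsNHNH2, NaOAc, DME/H2O, reflux
Reagents that add atoms: none
Why: Diimide reduction transfers H2 to the C=C bond in a concerted, metal-free way, so the aryl bromide should survive.

**Step 6**
Reactants: 11 ethyl prop-1-enyl ether (E/Z mixture)
Product: 13 (Z)-2-bromo-1-ethoxyprop-1-ene, via dibromo ether 12 (not isolated)
Conditions: Br2, CH2Cl2, −78 °C; then PhNEt2, heat, distillation
Reagents that add atoms: bromine, BrBr
Why: Bromine addition to the enol ether and amine-induced E1-type dehydrobromination of the alpha-bromo ether (the known route to beta-bromo enol ethers) should favour the isomer with Br cis to OEt, which is purified by distillation.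

**Step 7**
Reactants: 14 diisopropyl squarate; 15 (2-phenylethyl)magnesium chloride
Product: 18 3-(propan-2-yloxy)-4-(2-phenylethyl)cyclobut-3-ene-1,2-dione, via chloromagnesium alkoxide 16 (not isolated), via trifluoroacetate 17 (not isolated)
Conditions: THF, −78 °C; then (CF3CO)2O, −78 °C; aq. NaHCO3, rt
Reagents that add atoms: water, O
Why: 1,2-Addition to one squarate carbonyl, then acylation and ionization to the alkoxy-stabilized cyclobutenyl cation, which water attacks at the isopropoxy-bearing terminus with loss of propan-2-ol (the standard squarate-to-cyclobutenedione sequence).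

**Step 8**
Reactants: 18 3-(propan-2-yloxy)-4-(2-phenylethyl)cyclobut-3-ene-1,2-dione; 13 (Z)-2-bromo-1-ethoxyprop-1-ene
Product: 21 4-[(Z)-1-ethoxyprop-1-en-2-yl]-4-methoxy-3-(propan-2-yloxy)-2-(2-phenylethyl)cyclobut-2-en-1-one (racemic), via vinyllithium 19 (not isolated), via lithium alkoxide 20 (not isolated)
Conditions: 13, t-BuLi (2 equiv), Et2O, −78 °C; then 18, THF, −78 °C; then MeOTf, −78 to 0 °C
Reagents that add atoms: methyl trifluoromethanesulfonate, COS(=O)(=O)C(F)(F)F
Why: Bromine–lithium exchange with retention gives the vinyllithium with Li syn to OEt (no anti-elimination at −78 °C); it should add to the carbonyl next to the isopropoxy-bearing carbon because the other carbonyl is deactivated as a vinylogous ester, and MeOTf caps the tertiary alkoxide, whose racemic stereocentre is destroyed in step 10.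

**Step 9**
Reactants: 10 1-bromo-2,4,5-trimethoxy-3-methyl-6-[2-(2-methoxyphenyl)ethyl]benzene; 21 4-[(Z)-1-ethoxyprop-1-en-2-yl]-4-methoxy-3-(propan-2-yloxy)-2-(2-phenylethyl)cyclobut-2-en-1-one
Product: 25 4-[(Z)-1-ethoxyprop-1-en-2-yl]-4-methoxy-2-(2-phenylethyl)-3-{2,4,5-trimethoxy-3-methyl-6-[2-(2-methoxyphenyl)ethyl]phenyl}cyclobut-2-en-1-one (racemic), via aryllithium 22 (not isolated), via lithium alkoxide 23 (not isolated), via trifluoroacetate 24 (not isolated)
Conditions: 10, n-BuLi, THF, −78 °C; then 21, −78 to −40 °C; then (CF3CO)2O, −78 °C; aq. NaHCO3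
Reagents that add atoms: water, O
Why: 1,2-Addition of the aryllithium to the vinylogous ester carbonyl, then acylative ionization and hydrolysis of the isopropoxy-stabilized cation (Stork–Danheiser-type carbonyl transposition); in a four-membered ring this and a 1,4-addition/elimination give the same constitution, and the methyl ether at C4 cannot ionize.

**Step 10**
Reactants: 25 4-[(Z)-1-ethoxyprop-1-en-2-yl]-4-methoxy-2-(2-phenylethyl)-3-{2,4,5-trimethoxy-3-methyl-6-[2-(2-methoxyphenyl)ethyl]phenyl}cyclobut-2-en-1-one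
Product: 28 2-ethoxy-4-methoxy-3-methyl-6-(2-phenylethyl)-5-{2,4,5-trimethoxy-3-methyl-6-[2-(2-methoxyphenyl)ethyl]phenyl}phenol, via dienylketene 26 (not isolated), via cyclohexadienone 27 (not isolated)
Conditions: degassed p-xylene (high dilution), 140 °C
Reagents that add atoms: none
Why: Heat should open the cyclobutenone by conrotatory 4π electrocyclic cleavage of its C(=O)–C(OMe) bond (C3–C6 of ring B), the methoxy group rotating outward so that the 1-ethoxypropenyl group ends cis to the new ketene in 26. A disrotatory 6π electrocyclization then joins the ketene carbon (C3) to the ethoxy-bearing vinyl carbon (C4), closing the six-membered ring B as cyclohexa-2,4-dienone 27, which aromatizes by enolization to phenol 28. The closest known reaction type is the thermal ring expansion of 4-alkenyl-4-hydroxy- or 4-alkoxycyclobutenones to hydroquinone derivatives. No stereocentre remains, since the quaternary carbon of 25 becomes an arene carbon and the sp3 carbon of 27 is planarized on tautomerization. The step needs outward rotation of the oxygen substituent (secured by the donor methoxy group at C4) and cyclization of the ketene in preference to intermolecular trapping (secured by dilution in an aprotic solvent); regiochemistry is fixed because all six ring carbons and their substituents are already placed in 25.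

**Step 11**
Reactants: 28 2-ethoxy-4-methoxy-3-methyl-6-(2-phenylethyl)-5-{2,4,5-trimethoxy-3-methyl-6-[2-(2-methoxyphenyl)ethyl]phenyl}phenol
Product: 29 2-ethoxy-5-{4-methoxy-5-methyl-2-[2-(2-methoxyphenyl)ethyl]-3,6-dioxocyclohexa-1,4-dien-1-yl}-3-methyl-6-(2-phenylethyl)cyclohexa-2,5-diene-1,4-dione
Conditions: (NH4)2Ce(NO3)6, MeCN/H2O, 0 °C
Reagents that add atoms: water, O
Why: Oxidative demethylation of the 4-methoxyphenol (ring B) and of the para-dimethoxy pair (ring A) should give both para-quinones while the isolated anisole stays intact; an ortho-quinone formed instead would converge on the same hydroxyquinone tautomer in step 12.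

**Step 12**
Reactants: 29 2-ethoxy-5-{4-methoxy-5-methyl-2-[2-(2-methoxyphenyl)ethyl]-3,6-dioxocyclohexa-1,4-dien-1-yl}-3-methyl-6-(2-phenylethyl)cyclohexa-2,5-diene-1,4-dione
Product: 31 2-hydroxy-5-{4-hydroxy-5-methyl-2-[2-(2-methoxyphenyl)ethyl]-3,6-dioxocyclohexa-1,4-dien-1-yl}-3-methyl-6-(2-phenylethyl)cyclohexa-2,5-diene-1,4-dione (CNP0202346.0), via disodium salt 30 (not isolated)
Conditions: 2 M NaOH, MeOH/THF, rt; then 1 M HCl
Reagents that add atoms: sodium hydroxide, [Na+].[OH-]
Why: Addition–elimination of hydroxide at the alkoxy-bearing carbon of each 2-alkoxy-1,4-benzoquinone (vinylogous ester saponification) is driven by formation of the vinylogous carboxylate; acidification gives the bis(hydroxyquinone).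

**Compound list**

1 | 1,2,4-trimethoxybenzene | COc1ccc(OC)c(OC)c1 | starting material
2 | (2,3,6-trimethoxyphenyl)lithium | COc1ccc(OC)c([Li])c1OC | intermediate
3 | 1,2,4-trimethoxy-3-methylbenzene | COc1ccc(OC)c(C)c1OC | intermediate
4 | 1-bromo-2,4,5-trimethoxy-3-methylbenzene | COc1cc(Br)c(OC)c(C)c1OC | intermediate
5 | 1-bromo-2-[chloro(methoxy)methyl]-3,4,6-trimethoxy-5-methylbenzene (racemic) | COC(Cl)c1c(Br)c(OC)c(C)c(OC)c1OC | intermediate
6 | 2-bromo-3,5,6-trimethoxy-4-methylbenzaldehyde | COc1c(C=O)c(Br)c(OC)c(C)c1OC | intermediate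
7 | (2-methoxybenzyl)triphenylphosphonium chloride | COc1ccccc1C[P+](c1ccccc1)(c1ccccc1)c1ccccc1.[Cl-] | starting material
8 | (2-methoxybenzylidene)triphenylphosphorane | COc1ccccc1C=P(c1ccccc1)(c1ccccc1)c1ccccc1 | intermediate
9 | 1-bromo-2,4,5-trimethoxy-3-methyl-6-[2-(2-methoxyphenyl)ethenyl]benzene (E/Z mixture) | COc1ccccc1C=Cc1c(Br)c(OC)c(C)c(OC)c1OC | intermediate
10 | 1-bromo-2,4,5-trimethoxy-3-methyl-6-[2-(2-methoxyphenyl)ethyl]benzene | COc1ccccc1CCc1c(Br)c(OC)c(C)c(OC)c1OC | intermediate
11 | ethyl prop-1-enyl ether (E/Z mixture) | CCOC=CC | starting material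
12 | 1,2-dibromo-1-ethoxypropane (diastereomer mixture) | CCOC(Br)C(C)Br | intermediate
13 | (Z)-2-bromo-1-ethoxyprop-1-ene | CCO/C=C(/C)Br | intermediate
14 | diisopropyl squarate, 3,4-di(propan-2-yloxy)cyclobut-3-ene-1,2-dione | CC(C)OC1=C(OC(C)C)C(=O)C1=O | starting material
15 | (2-phenylethyl)magnesium chloride | Cl[Mg]CCc1ccccc1 | starting material
16 | chloromagnesium 4-oxo-1-(2-phenylethyl)-2,3-di(propan-2-yloxy)cyclobut-2-en-1-olate (racemic) | CC(C)OC1=C(OC(C)C)C(O[Mg]Cl)(CCc2ccccc2)C1=O | intermediate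
17 | 4-oxo-1-(2-phenylethyl)-2,3-di(propan-2-yloxy)cyclobut-2-en-1-yl trifluoroacetate (racemic) | CC(C)OC1=C(OC(C)C)C(OC(=O)C(F)(F)F)(CCc2ccccc2)C1=O | intermediate
18 | 3-(propan-2-yloxy)-4-(2-phenylethyl)cyclobut-3-ene-1,2-dione | CC(C)OC1=C(CCc2ccccc2)C(=O)C1=O | intermediate
19 | [(E)-1-ethoxyprop-1-en-2-yl]lithium (Li cis to OEt) | CCO/C=C(/C)[Li] | intermediate
20 | lithium 1-[(Z)-1-ethoxyprop-1-en-2-yl]-4-oxo-3-(2-phenylethyl)-2-(propan-2-yloxy)cyclobut-2-en-1-olate (racemic) | CCO/C=C(/C)C1(O[Li])C(OC(C)C)=C(CCc2ccccc2)C1=O | intermediate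
21 | 4-[(Z)-1-ethoxyprop-1-en-2-yl]-4-methoxy-3-(propan-2-yloxy)-2-(2-phenylethyl)cyclobut-2-en-1-one (racemic) | CCO/C=C(/C)C1(OC)C(OC(C)C)=C(CCc2ccccc2)C1=O | intermediate
22 | {2,4,5-trimethoxy-3-methyl-6-[2-(2-methoxyphenyl)ethyl]phenyl}lithium | COc1ccccc1CCc1c([Li])c(OC)c(C)c(OC)c1OC | intermediate
23 | lithium 1-aryl-4-[(Z)-1-ethoxyprop-1-en-2-yl]-4-methoxy-2-(2-phenylethyl)-3-(propan-2-yloxy)cyclobut-2-en-1-olate (aryl as in 22; diastereomer mixture) | CCO/C=C(/C)C1(OC)C(OC(C)C)=C(CCc2ccccc2)C1(O[Li])c1c(CCc2ccccc2OC)c(OC)c(OC)c(C)c1OC | intermediate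
24 | trifluoroacetate ester of the alcohol corresponding to 23 (diastereomer mixture) | CCO/C=C(/C)C1(OC)C(OC(C)C)=C(CCc2ccccc2)C1(OC(=O)C(F)(F)F)c1c(CCc2ccccc2OC)c(OC)c(OC)c(C)c1OC | intermediate
25 | 4-[(Z)-1-ethoxyprop-1-en-2-yl]-4-methoxy-2-(2-phenylethyl)-3-{2,4,5-trimethoxy-3-methyl-6-[2-(2-methoxyphenyl)ethyl]phenyl}cyclobut-2-en-1-one (racemic) | CCO/C=C(/C)C1(OC)C(=O)C(CCc2ccccc2)=C1c1c(CCc2ccccc2OC)c(OC)c(OC)c(C)c1OC | intermediate
26 | 6-ethoxy-4-methoxy-5-methyl-2-(2-phenylethyl)-3-aryl-hexa-1,3,5-trien-1-one (aryl as in 22; propenyl group cis to the ketene carbon) | CCO/C=C(/C)\C(OC)=C(\c1c(CCc2ccccc2OC)c(OC)c(OC)c(C)c1OC)C(CCc1ccccc1)=C=O | intermediate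
27 | 6-ethoxy-4-methoxy-5-methyl-2-(2-phenylethyl)-3-aryl-cyclohexa-2,4-dien-1-one (aryl as in 22; racemic) | CCOC1C(=O)C(CCc2ccccc2)=C(c2c(CCc3ccccc3OC)c(OC)c(OC)c(C)c2OC)C(OC)=C1C | intermediate
28 | 2-ethoxy-4-methoxy-3-methyl-6-(2-phenylethyl)-5-{2,4,5-trimethoxy-3-methyl-6-[2-(2-methoxyphenyl)ethyl]phenyl}phenol | CCOc1c(O)c(CCc2ccccc2)c(-c2c(CCc3ccccc3OC)c(OC)c(OC)c(C)c2OC)c(OC)c1C | intermediate
29 | 2-ethoxy-5-{4-methoxy-5-methyl-2-[2-(2-methoxyphenyl)ethyl]-3,6-dioxocyclohexa-1,4-dien-1-yl}-3-methyl-6-(2-phenylethyl)cyclohexa-2,5-diene-1,4-dione | CCOC1=C(C)C(=O)C(C2=C(CCc3ccccc3OC)C(=O)C(OC)=C(C)C2=O)=C(CCc2ccccc2)C1=O | intermediate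
30 | disodium salt of 31 | [Na+].[Na+].COc1ccccc1CCC1=C(C2=C(CCc3ccccc3)C(=O)C([O-])=C(C)C2=O)C(=O)C(C)=C([O-])C1=O | intermediate
31 | 2-hydroxy-5-{4-hydroxy-5-methyl-2-[2-(2-methoxyphenyl)ethyl]-3,6-dioxocyclohexa-1,4-dien-1-yl}-3-methyl-6-(2-phenylethyl)cyclohexa-2,5-diene-1,4-dione | COc1ccccc1CCC1=C(C2=C(CCc3ccccc3)C(=O)C(O)=C(C)C2=O)C(=O)C(C)=C(O)C1=O | target

**Count**

Total steps: 12. Longest linear sequence: 9 steps (steps 1, 2, 3, 4, 5, 9, 10, 11, 12).

**Steps most likely to fail**

Step 9. Addition of the doubly ortho-substituted aryllithium to the carbonyl next to the quaternary carbon may be too slow, and the enol ether may be lost during the acylative transposition. The fallback exchanges the order of the two carbon nucleophiles; it sets out from 10 and 18 and comes back at 25. Aryllithium 22 (from 10 and n-BuLi) is added at −78 °C to the unhindered ketone carbonyl of dione 18 to give 4-hydroxy-3-(propan-2-yloxy)-2-(2-phenylethyl)-4-arylcyclobut-2-en-1-one F1. Treatment with 12 M HCl in CH2Cl2, the established second addition–hydrolysis cycle of squarate chemistry, should convert it into 3-(2-phenylethyl)-4-arylcyclobut-3-ene-1,2-dione F2. Vinyllithium 19 and MeOTf, as in step 8, then give 25. Regiocontrol is no longer built in, so the adduct at the other carbonyl has to be removed by chromatography.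

Step 8. The vinyllithium may lose lithium ethoxide by beta-elimination or lose its geometry before it adds, and O-methylation of the hindered alkoxide may be incomplete. The fallback installs the C4 oxygen of ring B after the ring is formed; it sets out from 18 and comes back at 31. CH2=C(CH3)MgBr is added to 18 at −78 °C and the alkoxide is methylated with MeOTf to give 4-methoxy-2-(2-phenylethyl)-4-(prop-1-en-2-yl)-3-(propan-2-yloxy)cyclobut-2-en-1-one F3. The conditions of step 9 give the 3-aryl cyclobutenone F4, and the conditions of step 10 give 4-methoxy-3-methyl-6-(2-phenylethyl)-5-arylphenol F5; the same C3–C4 bond of ring B is formed, now to a CH2 terminus. Oxidation with (NH4)2Ce(NO3)6 gives the bis-quinone F6, in which C4 of ring B carries hydrogen. Nucleophilic epoxidation of the only trisubstituted quinone double bond (H2O2, Na2CO3) gives the epoxide F7, and H2SO4 opens it to the 2-hydroxy-3-methylquinone F8, the classical conversion of a methylquinone into its hydroxy derivative. NaOH as in step 12 then gives 31.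

Step 3. Electrophilic attack may occur at the bromine-bearing carbon, the Lewis acid may cleave the flanked methyl ethers, and substitution at the last, hindered ring position may be slow. The fallback replaces electrophilic substitution by deprotonative metalation; it sets out from 4 and comes back at 6. Lithium 2,2,6,6-tetramethylpiperidide in THF at −78 °C removes the ring proton flanked by bromine and methoxy to give (2-bromo-3,5,6-trimethoxy-4-methylphenyl)lithium F9, which is formylated with DMF to give 6. The mixture is kept at −78 °C until the quench to avoid aryne formation.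

**Further compounds**

F1 | step 9 | 4-hydroxy-3-(propan-2-yloxy)-2-(2-phenylethyl)-4-{2,4,5-trimethoxy-3-methyl-6-[2-(2-methoxyphenyl)ethyl]phenyl}cyclobut-2-en-1-one (racemic) | CC(C)OC1=C(CCc2ccccc2)C(=O)C1(O)c1c(CCc2ccccc2OC)c(OC)c(OC)c(C)c1OC
F2 | step 9 | 3-(2-phenylethyl)-4-{2,4,5-trimethoxy-3-methyl-6-[2-(2-methoxyphenyl)ethyl]phenyl}cyclobut-3-ene-1,2-dione | O=C1C(=O)C(CCc2ccccc2)=C1c1c(CCc2ccccc2OC)c(OC)c(OC)c(C)c1OC
F3 | step 8 | 4-methoxy-2-(2-phenylethyl)-4-(prop-1-en-2-yl)-3-(propan-2-yloxy)cyclobut-2-en-1-one (racemic) | C=C(C)C1(OC)C(OC(C)C)=C(CCc2ccccc2)C1=O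
F4 | step 8 | 4-methoxy-2-(2-phenylethyl)-4-(prop-1-en-2-yl)-3-{2,4,5-trimethoxy-3-methyl-6-[2-(2-methoxyphenyl)ethyl]phenyl}cyclobut-2-en-1-one (racemic) | C=C(C)C1(OC)C(=O)C(CCc2ccccc2)=C1c1c(CCc2ccccc2OC)c(OC)c(OC)c(C)c1OC
F5 | step 8 | 4-methoxy-3-methyl-6-(2-phenylethyl)-5-{2,4,5-trimethoxy-3-methyl-6-[2-(2-methoxyphenyl)ethyl]phenyl}phenol | COc1c(C)cc(O)c(CCc2ccccc2)c1-c1c(CCc2ccccc2OC)c(OC)c(OC)c(C)c1OC
F6 | step 8 | 3-{4-methoxy-5-methyl-2-[2-(2-methoxyphenyl)ethyl]-3,6-dioxocyclohexa-1,4-dien-1-yl}-5-methyl-2-(2-phenylethyl)cyclohexa-2,5-diene-1,4-dione | CC1=CC(=O)C(CCc2ccccc2)=C(C2=C(CCc3ccccc3OC)C(=O)C(OC)=C(C)C2=O)C1=O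
F7 | step 8 | epoxide of F6 at the methyl-bearing double bond of ring B (1-methyl-7-oxabicyclo[4.1.0]hept-3-ene-2,5-dione core; racemic) | CC12OC1C(=O)C(CCc1ccccc1)=C(C1=C(CCc3ccccc3OC)C(=O)C(OC)=C(C)C1=O)C2=O
F8 | step 8 | 2-hydroxy-5-{4-methoxy-5-methyl-2-[2-(2-methoxyphenyl)ethyl]-3,6-dioxocyclohexa-1,4-dien-1-yl}-3-methyl-6-(2-phenylethyl)cyclohexa-2,5-diene-1,4-dione | COC1=C(C)C(=O)C(C2=C(CCc3ccccc3)C(=O)C(O)=C(C)C2=O)=C(CCc2ccccc2OC)C1=O
F9 | step 3 | (2-bromo-3,5,6-trimethoxy-4-methylphenyl)lithium | COc1c([Li])c(Br)c(OC)c(C)c1OC
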